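## The problem

Michaolide F (43) is a cembranolide: a 14-membered carbocycle (C1–C14) trans-fused at C1/C2 to an α-methylene-γ-butyrolactone (C15 α-carbon, C16 carbonyl, C17 methylene). It carries a trisubstituted C3–C4 epoxide (methyl on C4), an acetate on C5, a free hydroxyl on C14 and two E-trisubstituted olefins, C7=C8 and C11=C12.

All six stereocentres lie in one run, C14–C1–C2–C3–C4–C5, while C6–C13 is stereochemically blank apart from olefin geometry. The ring should therefore be closed in the blank half and the stereo-run built in open chain under reagent control.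

C3/C4 can be set by asymmetric epoxidation of an allylic alcohol. The C2 oxygen is erythro and the C5 oxygen threo to the epoxide, the opposite of what hydroxyl-directed epoxidation from either neighbour would be expected to give, so the epoxide has to come first and C2 and C5 have to be made by additions to epoxy aldehydes. C1 and C2 are an anti pair that a crotyl-type addition can set together, and C14 can be taken from the chiral pool.

The α-methylene lactone is a Michael acceptor and does not survive soft carbanions or dissolving metals. The epoxide is sensitive to acid and Lewis acid, the acetate to base, and the free C14 hydroxyl is γ to C16 and can translactonise under base.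

C9–C10 is the only ring bond between two allylic methylene carbons. C10–C11=C12 is a prenyl-type allyl unit with a primary terminus at C10, and C9 can carry two sulfonyl groups as a stabilised carbanion. Closing the ring there creates no stereocentre.

## Retrosynthesis

**43 back to 40.** The last operations are O–Si and O–acyl changes only. The C14 silyl ether of 42 is cleaved last under non-basic conditions; the C5 acetate of 42 comes from alcohol 41, which comes from the triethylsilyl ether 40. The acetate could not have been carried earlier because the methylenation needs a strong base.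

**40 back to 35.** The C15=C17 bond is cut to the saturated lactone 37 (through Mannich base 38), and the two C9–H bonds of 37 are cut to the C9–S bonds of macrocycle 35. The methylene group must come after the carbanion chemistry and the dissolving-metal step, both of which it would not survive.

**35 back to 34 (key cut, C9–C10).** Opening the ring here gives the acyclic carbonate 34 with all six stereocentres already in place.
- Cuts at C5–C6, C13–C14 or C1–C2 would create a stereocentre during macrocyclisation, where facial control is least predictable.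
- Ring-closing metathesis at C7=C8 or C11=C12 would have to make a trisubstituted olefin of defined geometry inside a 14-membered ring.
- The forward reaction must attack C10 rather than C12, keep the E olefin, and cyclise rather than oligomerise.

**34 back to 28.** The carbonate of 34 comes from alcohol 33 and its 4-methoxybenzyl ether 32. The lactone C16–O2 bond of 32 is cut to diol 30, whose C16 hydroxyl comes from the vinyl group of homoallylic alcohol 28. A vinyl group as the latent C15–C16 unit lets the lactone be formed only after the two halves are joined.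

**28 back to 14 and 26 (C1–C2).** This cut divides the molecule into an epoxy aldehyde 14 (C2–C9) and an allene 26 (C10–C16). Hydroboration of 26 gives the E-γ-substituted allylborane 27, which adds to 14 anti-selectively and sets C1 and C2 in one step under control of the boron ligands. An auxiliary-controlled succinate aldol would set the same two centres but leave C14 as an acyl group, and the C10–C13 chain would then have to be attached to a lactone-bearing intermediate.

**14 back to 6.** The C2 aldehyde comes from alcohol 13 and its ether 12. The second C9–S bond of 12 is cut to the allylic sulfone 11, since C9 is bound directly to the olefinic C8 and the geminal bis-sulfone cannot be made by alkylating bis(phenylsulfonyl)methane. Sulfone 11 comes from alcohol 9 (via bromide 10) and enal 8. The C7=C8 bond of 8 is cut to the terminal olefin 7 and methacrolein, and 7 is the silyl ether of 6.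

**6 back to 1.** The C5–C6 bond is cut to epoxy aldehyde 5 and an allylborane. Aldehyde 5 comes from epoxy alcohol 4, whose epoxide comes from E-allylic alcohol 3, made from prenyl ether 2 and prenol 1. The E geometry and both epoxide stereocentres thus come from prenol and one catalytic step.

**26 back to 15 and 19.** The allene comes from alkyne 24 (through amine 25), and 24 from ester 22 (through aldehyde 23) and hydroxy ester 21. The C12–C13 bond of 21 is cut to the alkenylmagnesium 20, made from vinyl iodide 18, and methyl (R)-glycidate 19. Iodide 18 comes from 17 and but-2-yn-1-ol 15 (through the alkenylzirconium 16). C14 is bought with the glycidate and the C11=C12 geometry is fixed by a syn hydrometalation.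

## Roads not taken

**Alternative 1: iodolactonisation–epoxide relay.**
- Cut: the lactone C2–O and epoxide C3–O bonds are made last, on a preformed macrocyclic 2Z-olefinic hydroxy acid A1.
- Forward step: iodine activates C2=C3, the carboxylate closes the lactone anti to iodine, and base lets the C4 alkoxide displace iodide to give the silyl ether A2 of the target.
- Merits: two rings and two stereocentres in one flask at a late stage, with the acetate and methylene group already in place; no sulfone removal and no late methylenation.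
- Weak points: A1 has three trisubstituted-type olefins, and C7=C8 and C11=C12 are at least as nucleophilic toward iodine as C2=C3. The face of attack is decided by the conformation of a 14-membered ring. The carboxylate is that of an acrylic acid and the neighbouring acetate can participate.
- Comparison: its endgame is clearly shorter. The chosen plan sets against that the fact that C2, C3 and C4 are fixed in open chain by reagent control before the ring exists.

**Alternative 2: [2,3]-Wittig ring contraction.**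
- Cut: C1–C14, from the 17-membered α-stannyl allyl ether A3.
- Forward step: tin–lithium exchange and rearrangement give A4, contracting the ring to 14 members, setting C1 and C14 and unveiling the C15=C17 methylene.
- Merits: two stereocentres and the methylene carbon in one step, with no activating groups to remove afterwards.
- Weak points: A3 needs a stereodefined α-alkoxystannane and a macrocyclic etherification. Competing [1,2]-shift and the sense of the two new stereocentres depend on the conformation of a large ring. A4 is still several oxidation and protecting-group steps from the lactone.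
- Comparison: it is better in bond economy at the ring-forming step. The chosen closure forms no stereocentre and so cannot fail stereochemically.

**Alternative 3: ring-closing alkyne metathesis, then trans-methylation.**
- Cut: C11≡C12, from the methyl-capped diyne A5.
- Forward step: a molybdenum alkylidyne closes the cycloalkyne A6; hydroxyl-directed trans-hydrometalation and methylation then make the E-C11=C12 olefin.
- Merits: alkyne metathesis is reliable for large rings and tolerant of the oxygenation, so A6 can carry epoxide, acetate and methylene lactone and the endgame is two steps.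
- Weak points: the C11=C12 geometry and the position of the methyl group rest on a hydrometalation directed by the C14 hydroxyl on a substrate that also holds an α-methylene lactone. A stannane and a copper/palladium methylation must be used at the very end on the complete, base-sensitive molecule.
- Comparison: in functional-group economy it is at least as good as the chosen plan. The chosen plan offers olefins of defined geometry made on small fragments and a ring closure that needs no tin.

Key step: step 24

Assumptions: ring atoms are numbered C1–C14 and lactone carbons C15–C17 as above, and the same locants are used for open-chain precursors. CIP descriptors at C1, C3 and C4 change when neighbouring groups change although the spatial arrangement does not. (−)-Ipc2BH is prepared from (+)-α-pinene and BH3·SMe2 as a reagent and is not counted as a step.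

## Route

Step 1
Reactants: 1 prenol
Product: 2 prenyl 4-methoxybenzyl ether
Conditions: NaH, 4-methoxybenzyl chloride, n-Bu4NI (cat.), THF/DMF, 0 °C → rt
Reagents that add atoms: 4-methoxybenzyl chloride, COc1ccc(CCl)cc1
Why: Williamson etherification; the 4-methoxybenzyl ether survives base, hydride and organometallic steps and is later removed oxidatively beside silyl ethers.

Step 2
Reactants: 2 prenyl 4-methoxybenzyl ether
Product: 3 (2E)-4-[(4-methoxybenzyl)oxy]-2-methylbut-2-en-1-ol
Conditions: SeO2 (cat.), t-BuOOH, salicylic acid (cat.), CH2Cl2, rt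
Reagents that add atoms: tert-butyl hydroperoxide (oxygen atom, relayed through SeO2), CC(C)(C)OO
Why: Allylic oxidation (ene reaction, then [2,3]-sigmatropic shift) is selective for the E-methyl group of a prenyl ether, so the E geometry comes from prenol.

Step 3
Reactants: 3 (2E)-4-[(4-methoxybenzyl)oxy]-2-methylbut-2-en-1-ol
Product: 4 [(2S,3S)-3-{[(4-methoxybenzyl)oxy]methyl}-2-methyloxiran-2-yl]methanol
Conditions: Ti(OiPr)4 (cat.), L-(+)-diethyl tartrate (cat.), t-BuOOH, 4 Å MS, CH2Cl2, −20 °C
Reagents that add atoms: tert-butyl hydroperoxide, CC(C)(C)OO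
Why: Sharpless asymmetric epoxidation of a 2-methyl E-allylic alcohol; L-(+)-tartrate delivers oxygen to the face that gives the (2S,3S)-epoxide, which is C4 and C3 of the target, under reagent control.

Step 4
Reactants: 4 epoxy alcohol
Product: 5 (2R,3S)-3-{[(4-methoxybenzyl)oxy]methyl}-2-methyloxirane-2-carbaldehyde
Conditions: Dess–Martin periodinane, NaHCO3, CH2Cl2, 0 °C → rt
Reagents that add atoms: none
Why: Buffered Dess–Martin oxidation; the α-carbon is quaternary, so the aldehyde cannot epimerise.

Step 5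
Reactants: 5 epoxy aldehyde
Product: 6 (1R)-1-[(2S,3S)-3-{[(4-methoxybenzyl)oxy]methyl}-2-methyloxiran-2-yl]but-3-en-1-ol
Conditions: (+)-Ipc2BOMe, allylMgBr, Et2O, −78 °C → rt; then 5, −78 °C; NaOH, H2O2
Reagents that add atoms: allylmagnesium bromide, C=CC[Mg]Br
Why: Brown allylation; the (+)-Ipc2B reagent from (−)-α-pinene adds allyl to the Re face through a chair transition state, giving the 5R alcohol (threo to the epoxide) under reagent control, against the modest anti preference of the epoxy aldehyde.

Step 6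
Reactants: 6 homoallylic alcohol
Product: 7 triethylsilyl ether of 6
Conditions: Et3SiOTf, 2,6-lutidine, CH2Cl2, −78 °C
Reagents that add atoms: triethylsilyl trifluoromethanesulfonate, CC[Si](CC)(CC)OS(=O)(=O)C(F)(F)F
Why: Silylation of a hindered secondary alcohol with the silyl triflate; triethylsilyl is chosen so that it can later be removed beside the C14 tert-butyldimethylsilyl ether.

Step 7
Reactants: 7 terminal olefin
Product: 8 (2E,5R)-5-[(2R,3S)-3-{[(4-methoxybenzyl)oxy]methyl}-2-methyloxiran-2-yl]-2-methyl-5-[(triethylsilyl)oxy]pent-2-enal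
Conditions: methacrolein (excess), second-generation Hoveyda–Grubbs catalyst [RuCl2(H2IMes)(=CH–C6H4-2-OiPr)] (5 mol %), CH2Cl2, 40 °C
Reagents that add atoms: methacrolein, C=C(C)C=O
Why: Olefin cross-metathesis of a terminal alkene with an electron-poor 1,1-disubstituted partner that does not homodimerise; the E-2-methyl enal is strongly favoured, which sets the C7=C8 geometry.

Step 8
Reactants: 8 enal
Product: 9 (2E,5R)-5-[(2R,3S)-3-{[(4-methoxybenzyl)oxy]methyl}-2-methyloxiran-2-yl]-2-methyl-5-[(triethylsilyl)oxy]pent-2-en-1-ol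
Conditions: NaBH4, CeCl3·7H2O, MeOH, −20 °C
Reagents that add atoms: none
Why: Luche reduction gives clean 1,2-reduction of the enal and leaves epoxide and silyl ether alone.

Step 9
Reactants: 9 allylic alcohol
Product: 11 allylic phenyl sulfone (C9–SO2Ph), via allylic bromide 10 (not isolated)
Conditions: CBr4, PPh3, 2,6-lutidine, CH2Cl2, 0 °C; then PhSO2Na, DMF, rt
Reagents that add atoms: sodium benzenesulfinate, [Na+].[O-]S(=O)c1ccccc1; carbon tetrabromide (bromine of 10 only), BrC(Br)(Br)Br
Why: Appel bromination, then S-alkylation of sulfinate by SN2 at the primary allylic carbon; the olefin geometry is not touched.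

Step 10
Reactants: 11 allylic phenyl sulfone
Product: 12 allylic geminal bis(phenylsulfonyl) compound (C9)
Conditions: LiN(SiMe3)2 (2.2 equiv), THF, −78 °C; PhSO2F; then aq. NH4Cl
Reagents that add atoms: benzenesulfonyl fluoride, O=S(=O)(F)c1ccccc1
Why: C-Sulfonylation of an α-sulfonyl carbanion with a sulfonyl fluoride (the fluoride transfers the sulfonyl group, not halogen); the second equivalent of base is taken up by the more acidic product, and the charge between sulfur and the allyl unit reacts at the α-carbon.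

Step 11
Reactants: 12 bis-sulfone, 4-methoxybenzyl ether
Product: 13 [(2S,3R)-3-methyl-3-{(1R,3E)-4-methyl-5,5-bis(phenylsulfonyl)-1-[(triethylsilyl)oxy]pent-3-en-1-yl}oxiran-2-yl]methanol
Conditions: DDQ, CH2Cl2/pH 7 buffer, 0 °C
Reagents that add atoms: none
Why: Oxidative cleavage of the 4-methoxybenzyl ether by hydride abstraction; silyl ether, epoxide and the electron-poor olefin are inert.

Step 12
Reactants: 13 epoxy alcohol
Product: 14 (2R,3R)-3-methyl-3-{(1R,3E)-4-methyl-5,5-bis(phenylsulfonyl)-1-[(triethylsilyl)oxy]pent-3-en-1-yl}oxirane-2-carbaldehyde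
Conditions: Dess–Martin periodinane, NaHCO3, CH2Cl2, 0 °C
Reagents that add atoms: none
Why: Buffered Dess–Martin oxidation of a 2,3-epoxy alcohol to the epoxy aldehyde, which is used at once.

Step 13
Reactants: 15 but-2-yn-1-ol
Product: 17 (2E)-3-iodobut-2-en-1-ol, via alkenylzirconocene 16 (not isolated)
Conditions: Cp2Zr(H)Cl (2.2 equiv), THF, rt; then I2, 0 °C
Reagents that add atoms: iodine, II
Why: Hydrozirconation with the Schwartz reagent is a syn addition that, after O-metalation, places zirconium on C3 remote from oxygen; iodinolysis with retention gives the E-iodide.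

Step 14
Reactants: 17 (2E)-3-iodobut-2-en-1-ol
Product: 18 1-({[(2E)-3-iodobut-2-en-1-yl]oxy}methyl)-4-methoxybenzene
Conditions: NaH, 4-methoxybenzyl chloride, n-Bu4NI (cat.), THF, 0 °C → rt
Reagents that add atoms: 4-methoxybenzyl chloride, COc1ccc(CCl)cc1
Why: Williamson etherification; the vinyl iodide is inert to the alkoxide.

Step 15
Reactants: 18 vinyl iodide; 19 methyl (2R)-oxirane-2-carboxylate
Product: 21 methyl (2R,4E)-2-hydroxy-6-[(4-methoxybenzyl)oxy]-4-methylhex-4-enoate, via alkenylmagnesium chloride 20 (not isolated)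
Conditions: i-PrMgCl·LiCl, THF, 0 °C → rt; then CuI (10 mol %), 19, −40 °C; aq. NH4Cl
Reagents that add atoms: none
Why: Iodine–magnesium exchange with retention of olefin geometry, then copper-catalysed SN2 opening of the glycidate at its unsubstituted carbon; C14 comes unchanged from 19 and the E-C11=C12 olefin from 18.

Step 16
Reactants: 21 hydroxy ester
Product: 22 methyl (2R,4E)-2-[(tert-butyldimethylsilyl)oxy]-6-[(4-methoxybenzyl)oxy]-4-methylhex-4-enoate
Conditions: t-BuMe2SiCl, imidazole, DMF, rt
Reagents that add atoms: tert-butyldimethylsilyl chloride, CC(C)(C)[Si](C)(C)Cl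
Why: Standard silylation; this ether has to last until the final step.

Step 17
Reactants: 22 silyloxy ester
Product: 24 tert-butyl{[(3R,5E)-7-[(4-methoxybenzyl)oxy]-5-methylhept-5-en-1-yn-3-yl]oxy}dimethylsilane, via silyloxy aldehyde 23 (not isolated)
Conditions: i-Bu2AlH, CH2Cl2, −78 °C; then MeOH, K2CO3, dimethyl (1-diazo-2-oxopropyl)phosphonate, −78 °C → rt
Reagents that add atoms: dimethyl (1-diazo-2-oxopropyl)phosphonate (terminal alkyne carbon), CC(=O)C(=[N+]=[N-])P(=O)(OC)OC
Why: Partial reduction of the ester stops at the aluminium hemiacetal at −78 °C; Ohira–Bestmann homologation in the same flask under mild carbonate base gives the alkyne without epimerising the α-silyloxy centre.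

Step 18
Reactants: 24 terminal alkyne
Product: 26 tert-butyl{[(4R,6E)-8-[(4-methoxybenzyl)oxy]-6-methylocta-1,2,6-trien-4-yl]oxy}dimethylsilane, via propargylic amine 25 (not isolated)
Conditions: (CH2O)n, CuI, i-Pr2NH, 1,4-dioxane, reflux
Reagents that add atoms: paraformaldehyde (as formaldehyde), C=O
Why: Crabbé homologation; a copper-mediated Mannich reaction gives the propargylic amine, and 1,5-hydride transfer with loss of the imine gives the terminal allene.

Step 19
Reactants: 26 allene; 14 epoxy aldehyde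
Product: 28 (1S,2S,3S,4R,5R,7E,11E,14R)-14-[(tert-butyldimethylsilyl)oxy]-3,4-epoxy-10-[(4-methoxybenzyl)oxy]-9,9-bis(phenylsulfonyl)-5-[(triethylsilyl)oxy]-9,10-seco-17-norcembra-7,11,15-trien-2-ol, via allylborane 27 (not isolated)
Conditions: (−)-Ipc2BH [from (+)-α-pinene], THF, 0 °C → rt; then 14, −78 °C → rt; NaBO3·4H2O, THF/H2O
Reagents that add atoms: none
Why: Hydroboration of the terminal allene double bond puts boron on C16, and the first-formed Z-allylborane equilibrates by 1,3-boratropic shift to the E isomer; this adds through a chair transition state to give the anti C1/C2 pair, with the (+)-α-pinene-derived ligands directing attack to the Si face (C2 S), the face also preferred by the epoxy aldehyde itself (erythro to the epoxide).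

Step 20
Reactants: 28 homoallylic alcohol
Product: 30 (1S,2S,3S,4R,5R,7E,11E,14R)-14-[(tert-butyldimethylsilyl)oxy]-3,4-epoxy-10-[(4-methoxybenzyl)oxy]-9,9-bis(phenylsulfonyl)-5-[(triethylsilyl)oxy]-9,10-seco-17-norcembra-7,11-diene-2,16-diol, via bis-boryl intermediate 29 (not isolated)
Conditions: 9-BBN-H (3 equiv), THF, 0 °C → rt; then NaBO3·4H2O, H2O
Reagents that add atoms: sodium perborate (oxygen of the C16 hydroxyl), [Na+].[Na+].O[B-]1(O)OO[B-](O)(O)OO1
Why: 9-BBN hydroborates only the monosubstituted vinyl group, anti-Markovnikov; the two trisubstituted olefins are too hindered, and mild perborate oxidation avoids Payne rearrangement of the epoxy alcohol.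

Step 21
Reactants: 30 1,4-diol
Product: 32 (1S,2S,3S,4R,5R,7E,11E,14R)-14-[(tert-butyldimethylsilyl)oxy]-3,4-epoxy-10-[(4-methoxybenzyl)oxy]-9,9-bis(phenylsulfonyl)-5-[(triethylsilyl)oxy]-9,10-seco-17-norcembra-7,11-dien-16,2-olide, via lactol 31 (not isolated)
Conditions: TEMPO (cat.), PhI(OAc)2, CH2Cl2, rt
Reagents that add atoms: none
Why: Oxoammonium oxidation is selective for the primary alcohol; the hydroxy aldehyde closes to the lactol, which is oxidised on to the γ-lactone, and the trans ring fusion follows from the C1/C2 configuration already set.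

Step 22
Reactants: 32 lactone, 4-methoxybenzyl ether
Product: 33 C10 allylic alcohol
Conditions: DDQ, CH2Cl2/pH 7 buffer, 0 °C
Reagents that add atoms: none
Why: Oxidative removal of the 4-methoxybenzyl ether under buffered conditions leaves lactone, epoxide and both silyl ethers intact.

Step 23
Reactants: 33 C10 allylic alcohol
Product: 34 (1S,2S,3S,4R,5R,7E,11E,14R)-14-[(tert-butyldimethylsilyl)oxy]-3,4-epoxy-10-[(methoxycarbonyl)oxy]-9,9-bis(phenylsulfonyl)-5-[(triethylsilyl)oxy]-9,10-seco-17-norcembra-7,11-dien-16,2-olide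
Conditions: ClCO2Me, pyridine, CH2Cl2, 0 °C
Reagents that add atoms: methyl chloroformate, COC(=O)Cl
Why: Acylation of the primary allylic alcohol; pyridine is too weak a base to ionise the bis-sulfone.

Step 24
Reactants: 34 seco carbonate
Product: 35 (1S,2S,3S,4R,5R,7E,11E,14R)-14-[(tert-butyldimethylsilyl)oxy]-3,4-epoxy-9,9-bis(phenylsulfonyl)-5-[(triethylsilyl)oxy]-17-norcembra-7,11-dien-16,2-olide
Conditions: Pd(PPh3)4 (10 mol %), THF, 45 °C, syringe-pump addition to about 1 mM
Reagents that add atoms: none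
Why: Oxidative addition of zerovalent palladium to the C10 carbonate gives a cationic η3-allyl complex over C10–C12, carbon dioxide and methoxide, and the methoxide deprotonates the bis-sulfone so that no external base is needed. The soft carbanion attacks the allyl ligand on the face opposite palladium at the unsubstituted C10 terminus and forms C9–C10; the closest known reaction type is the palladium-catalysed macrocyclic allylic alkylation of bis(sulfonyl)methyl carbanions with allylic carbonates under neutral conditions. One ring closes, the 14-membered carbocycle, with all three allyl carbons inside the ring (attack at C12 would give a 12-membered ring with an exocyclic vinyl group). No stereocentre is formed. Attack at C10 rather than C12 is secured by the bulk of the tertiary carbanion and the fully substituted C12. The E-C11=C12 geometry is kept because syn/anti exchange would need an η1 intermediate at tertiary C12. Reaction through C9 rather than the vinylogous C7 follows from charge localisation between the two sulfonyl groups, and cyclisation rather than oligomerisation from slow addition into a dilute catalyst solution. The allylic C9–sulfonyl bonds ionise much more slowly than the carbonate at this temperature, and epoxide, lactone and silyl ethers do not react with the catalyst.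

Step 25
Reactants: 35 macrocyclic bis-sulfone
Product: 37 (1S,2S,3S,4R,5R,7E,11E,14R)-14-[(tert-butyldimethylsilyl)oxy]-3,4-epoxy-5-[(triethylsilyl)oxy]-17-norcembra-7,11-dien-16,2-olide, via mono-sulfone 36 (not isolated)
Conditions: 6 % Na/Hg, Na2HPO4, MeOH/THF, −20 °C
Reagents that add atoms: none
Why: Two successive reductive C–S cleavages by sodium amalgam; the phosphate buffer intercepts methoxide so lactone and silyl ethers survive, and low temperature favours protonation at C9 before the allylic anion equilibrates.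

Step 26
Reactants: 37 saturated lactone
Product: 38 17-(dimethylamino) lactone (Mannich base, C15 epimers)
Conditions: LiN(i-Pr)2, THF, −78 °C; then CH2=NMe2+ I−, −78 °C → rt
Reagents that add atoms: N,N-dimethylmethyleneiminium iodide (Eschenmoser's salt), C=[N+](C)C.[I-]
Why: Kinetic lactone enolate and Mannich aminomethylation; the lactone C15 methylene is the only acidic site, and the new C15 centre is removed in the next step.

Step 27
Reactants: 38 Mannich base
Product: 40 (1S,2S,3S,4R,5R,7E,11E,14R)-14-[(tert-butyldimethylsilyl)oxy]-3,4-epoxy-5-[(triethylsilyl)oxy]cembra-7,11,15(17)-trien-16,2-olide, via ammonium iodide 39 (not isolated)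
Conditions: MeI, MeOH, rt; then NaHCO3, CH2Cl2/H2O, rt
Reagents that add atoms: none
Why: Quaternisation of the amine, then E1cB loss of trimethylamine under bicarbonate gives the exocyclic methylene without strong base.

Step 28
Reactants: 40 bis-silyl ether
Product: 41 (1S,2S,3S,4S,5R,7E,11E,14R)-14-[(tert-butyldimethylsilyl)oxy]-3,4-epoxy-5-hydroxycembra-7,11,15(17)-trien-16,2-olide
Conditions: HF·pyridine, pyridine, THF, 0 °C
Reagents that add atoms: none
Why: Fluoride-mediated desilylation under pyridine buffering removes the more labile triethylsilyl ether and leaves the tert-butyldimethylsilyl ether.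

Step 29
Reactants: 41 C5 alcohol
Product: 42 (1S,2S,3S,4S,5R,7E,11E,14R)-5-acetoxy-14-[(tert-butyldimethylsilyl)oxy]-3,4-epoxycembra-7,11,15(17)-trien-16,2-olide
Conditions: Ac2O, pyridine, DMAP (cat.), CH2Cl2, rt
Reagents that add atoms: acetic anhydride, CC(=O)OC(C)=O
Why: Nucleophile-catalysed acetylation of the hindered secondary alcohol.

Step 30
Reactants: 42 silyl ether of the target
Product: 43 michaolide F
Conditions: HF·pyridine, THF, 0 °C → rt
Reagents that add atoms: none
Why: Acidic fluoride cleaves the last silyl ether without base, so the freed C14 hydroxyl does not translactonise and nothing adds to the methylene lactone.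

## Compound list

1 | 3-methylbut-2-en-1-ol (prenol) | CC(C)=CCO | starting material
2 | 1-methoxy-4-{[(3-methylbut-2-en-1-yl)oxy]methyl}benzene | CC(C)=CCOCc1ccc(OC)cc1 | intermediate
3 | (2E)-4-[(4-methoxybenzyl)oxy]-2-methylbut-2-en-1-ol | OC/C(C)=C/COCc1ccc(OC)cc1 | intermediate
4 | [(2S,3S)-3-{[(4-methoxybenzyl)oxy]methyl}-2-methyloxiran-2-yl]methanol | COc1ccc(COC[C@@H]2O[C@@]2(C)CO)cc1 | intermediate
5 | (2R,3S)-3-{[(4-methoxybenzyl)oxy]methyl}-2-methyloxirane-2-carbaldehyde | COc1ccc(COC[C@@H]2O[C@@]2(C)C=O)cc1 | intermediate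
6 | (1R)-1-[(2S,3S)-3-{[(4-methoxybenzyl)oxy]methyl}-2-methyloxiran-2-yl]but-3-en-1-ol | COc1ccc(COC[C@@H]2O[C@@]2(C)[C@H](O)CC=C)cc1 | intermediate
7 | triethyl{[(1R)-1-[(2R,3S)-3-{[(4-methoxybenzyl)oxy]methyl}-2-methyloxiran-2-yl]but-3-en-1-yl]oxy}silane | COc1ccc(COC[C@@H]2O[C@@]2(C)[C@H](O[Si](CC)(CC)CC)CC=C)cc1 | intermediate
8 | (2E,5R)-5-[(2R,3S)-3-{[(4-methoxybenzyl)oxy]methyl}-2-methyloxiran-2-yl]-2-methyl-5-[(triethylsilyl)oxy]pent-2-enal | COc1ccc(COC[C@@H]2O[C@@]2(C)[C@H](O[Si](CC)(CC)CC)C/C=C(\C)C=O)cc1 | intermediate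
9 | (2E,5R)-5-[(2R,3S)-3-{[(4-methoxybenzyl)oxy]methyl}-2-methyloxiran-2-yl]-2-methyl-5-[(triethylsilyl)oxy]pent-2-en-1-ol | COc1ccc(COC[C@@H]2O[C@@]2(C)[C@H](O[Si](CC)(CC)CC)C/C=C(\C)CO)cc1 | intermediate
10 | {[(1R,3E)-5-bromo-1-[(2R,3S)-3-{[(4-methoxybenzyl)oxy]methyl}-2-methyloxiran-2-yl]-4-methylpent-3-en-1-yl]oxy}triethylsilane | COc1ccc(COC[C@@H]2O[C@@]2(C)[C@H](O[Si](CC)(CC)CC)C/C=C(\C)CBr)cc1 | intermediate
11 | triethyl{[(1R,3E)-1-[(2R,3S)-3-{[(4-methoxybenzyl)oxy]methyl}-2-methyloxiran-2-yl]-4-methyl-5-(phenylsulfonyl)pent-3-en-1-yl]oxy}silane | COc1ccc(COC[C@@H]2O[C@@]2(C)[C@H](O[Si](CC)(CC)CC)C/C=C(\C)CS(=O)(=O)c3ccccc3)cc1 | intermediate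
12 | triethyl{[(1R,3E)-1-[(2R,3S)-3-{[(4-methoxybenzyl)oxy]methyl}-2-methyloxiran-2-yl]-4-methyl-5,5-bis(phenylsulfonyl)pent-3-en-1-yl]oxy}silane | COc1ccc(COC[C@@H]2O[C@@]2(C)[C@H](O[Si](CC)(CC)CC)C/C=C(\C)C(S(=O)(=O)c3ccccc3)S(=O)(=O)c3ccccc3)cc1 | intermediate
13 | [(2S,3R)-3-methyl-3-{(1R,3E)-4-methyl-5,5-bis(phenylsulfonyl)-1-[(triethylsilyl)oxy]pent-3-en-1-yl}oxiran-2-yl]methanol | OC[C@@H]1O[C@@]1(C)[C@H](O[Si](CC)(CC)CC)C/C=C(\C)C(S(=O)(=O)c1ccccc1)S(=O)(=O)c1ccccc1 | intermediate
14 | (2R,3R)-3-methyl-3-{(1R,3E)-4-methyl-5,5-bis(phenylsulfonyl)-1-[(triethylsilyl)oxy]pent-3-en-1-yl}oxirane-2-carbaldehyde | O=C[C@@H]1O[C@@]1(C)[C@H](O[Si](CC)(CC)CC)C/C=C(\C)C(S(=O)(=O)c1ccccc1)S(=O)(=O)c1ccccc1 | intermediate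
15 | but-2-yn-1-ol | CC#CCO | starting material
16 | O-zirconated (E)-alkenylzirconocene chloride from 15 (C3–Zr trans to the CH2O group; cyclopentadienyl rings drawn σ-bound) | C/C(=C\CO[Zr](Cl)(C1C=CC=C1)C1C=CC=C1)[Zr](Cl)(C1C=CC=C1)C1C=CC=C1 | intermediate
17 | (2E)-3-iodobut-2-en-1-ol | OC/C=C(\C)I | intermediate
18 | 1-({[(2E)-3-iodobut-2-en-1-yl]oxy}methyl)-4-methoxybenzene | COc1ccc(COC/C=C(\C)I)cc1 | intermediate
19 | methyl (2R)-oxirane-2-carboxylate (methyl (R)-glycidate) | COC(=O)[C@H]1CO1 | starting material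
20 | chlorido{(2E)-4-[(4-methoxybenzyl)oxy]but-2-en-2-yl}magnesium | COc1ccc(COC/C=C(\C)[Mg]Cl)cc1 | intermediate
21 | methyl (2R,4E)-2-hydroxy-6-[(4-methoxybenzyl)oxy]-4-methylhex-4-enoate | COc1ccc(COC/C=C(\C)C[C@@H](O)C(=O)OC)cc1 | intermediate
22 | methyl (2R,4E)-2-[(tert-butyldimethylsilyl)oxy]-6-[(4-methoxybenzyl)oxy]-4-methylhex-4-enoate | COc1ccc(COC/C=C(\C)C[C@@H](O[Si](C)(C)C(C)(C)C)C(=O)OC)cc1 | intermediate
23 | (2R,4E)-2-[(tert-butyldimethylsilyl)oxy]-6-[(4-methoxybenzyl)oxy]-4-methylhex-4-enal | COc1ccc(COC/C=C(\C)C[C@@H](O[Si](C)(C)C(C)(C)C)C=O)cc1 | intermediate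
24 | tert-butyl{[(3R,5E)-7-[(4-methoxybenzyl)oxy]-5-methylhept-5-en-1-yn-3-yl]oxy}dimethylsilane | COc1ccc(COC/C=C(\C)C[C@@H](O[Si](C)(C)C(C)(C)C)C#C)cc1 | intermediate
25 | (4R,6E)-4-[(tert-butyldimethylsilyl)oxy]-8-[(4-methoxybenzyl)oxy]-6-methyl-N,N-di(propan-2-yl)oct-6-en-2-yn-1-amine | COc1ccc(COC/C=C(\C)C[C@@H](O[Si](C)(C)C(C)(C)C)C#CCN(C(C)C)C(C)C)cc1 | intermediate
26 | tert-butyl{[(4R,6E)-8-[(4-methoxybenzyl)oxy]-6-methylocta-1,2,6-trien-4-yl]oxy}dimethylsilane | COc1ccc(COC/C=C(\C)C[C@@H](O[Si](C)(C)C(C)(C)C)C=C=C)cc1 | intermediate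
27 | B-[(2E,4R,6E)-4-[(tert-butyldimethylsilyl)oxy]-8-[(4-methoxybenzyl)oxy]-6-methylocta-2,6-dien-1-yl]diisopinocampheylborane (both isopinocampheyl groups from (+)-α-pinene) | COc1ccc(COC/C=C(\C)C[C@@H](O[Si](C)(C)C(C)(C)C)/C=C/CB([C@@H]2C[C@@H]3C[C@H]([C@H]2C)C3(C)C)[C@@H]2C[C@@H]3C[C@H]([C@H]2C)C3(C)C)cc1 | intermediate
28 | (1S,2S,3S,4R,5R,7E,11E,14R)-14-[(tert-butyldimethylsilyl)oxy]-3,4-epoxy-10-[(4-methoxybenzyl)oxy]-9,9-bis(phenylsulfonyl)-5-[(triethylsilyl)oxy]-9,10-seco-17-norcembra-7,11,15-trien-2-ol | COc1ccc(COC/C=C(\C)C[C@@H](O[Si](C)(C)C(C)(C)C)[C@@H](C=C)[C@H](O)[C@@H]2O[C@@]2(C)[C@H](O[Si](CC)(CC)CC)C/C=C(\C)C(S(=O)(=O)c3ccccc3)S(=O)(=O)c3ccccc3)cc1 | intermediate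
29 | 28 after hydroboration: C16 bound to one 9-borabicyclo[3.3.1]nonan-9-yl group and the C2 oxygen to a second | COc1ccc(COC/C=C(\C)C[C@@H](O[Si](C)(C)C(C)(C)C)[C@@H](CCB2C3CCCC2CCC3)[C@H](OB2C3CCCC2CCC3)[C@@H]2O[C@@]2(C)[C@H](O[Si](CC)(CC)CC)C/C=C(\C)C(S(=O)(=O)c3ccccc3)S(=O)(=O)c3ccccc3)cc1 | intermediate
30 | (1S,2S,3S,4R,5R,7E,11E,14R)-14-[(tert-butyldimethylsilyl)oxy]-3,4-epoxy-10-[(4-methoxybenzyl)oxy]-9,9-bis(phenylsulfonyl)-5-[(triethylsilyl)oxy]-9,10-seco-17-norcembra-7,11-diene-2,16-diol | COc1ccc(COC/C=C(\C)C[C@@H](O[Si](C)(C)C(C)(C)C)[C@@H](CCO)[C@H](O)[C@@H]2O[C@@]2(C)[C@H](O[Si](CC)(CC)CC)C/C=C(\C)C(S(=O)(=O)c3ccccc3)S(=O)(=O)c3ccccc3)cc1 | intermediate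
31 | 16,2-lactol of 30 (cyclic hemiacetal, C16 epimers) | COc1ccc(COC/C=C(\C)C[C@@H](O[Si](C)(C)C(C)(C)C)[C@H]2CC(O)O[C@@H]2[C@@H]3O[C@@]3(C)[C@H](O[Si](CC)(CC)CC)C/C=C(\C)C(S(=O)(=O)c4ccccc4)S(=O)(=O)c4ccccc4)cc1 | intermediate
32 | (1S,2S,3S,4R,5R,7E,11E,14R)-14-[(tert-butyldimethylsilyl)oxy]-3,4-epoxy-10-[(4-methoxybenzyl)oxy]-9,9-bis(phenylsulfonyl)-5-[(triethylsilyl)oxy]-9,10-seco-17-norcembra-7,11-dien-16,2-olide | COc1ccc(COC/C=C(\C)C[C@@H](O[Si](C)(C)C(C)(C)C)[C@H]2CC(=O)O[C@@H]2[C@@H]3O[C@@]3(C)[C@H](O[Si](CC)(CC)CC)C/C=C(\C)C(S(=O)(=O)c4ccccc4)S(=O)(=O)c4ccccc4)cc1 | intermediate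
33 | (1S,2S,3S,4R,5R,7E,11E,14R)-14-[(tert-butyldimethylsilyl)oxy]-3,4-epoxy-10-hydroxy-9,9-bis(phenylsulfonyl)-5-[(triethylsilyl)oxy]-9,10-seco-17-norcembra-7,11-dien-16,2-olide | OC/C=C(\C)C[C@@H](O[Si](C)(C)C(C)(C)C)[C@H]1CC(=O)O[C@@H]1[C@@H]2O[C@@]2(C)[C@H](O[Si](CC)(CC)CC)C/C=C(\C)C(S(=O)(=O)c3ccccc3)S(=O)(=O)c3ccccc3 | intermediate
34 | (1S,2S,3S,4R,5R,7E,11E,14R)-14-[(tert-butyldimethylsilyl)oxy]-3,4-epoxy-10-[(methoxycarbonyl)oxy]-9,9-bis(phenylsulfonyl)-5-[(triethylsilyl)oxy]-9,10-seco-17-norcembra-7,11-dien-16,2-olide | COC(=O)OC/C=C(\C)C[C@@H](O[Si](C)(C)C(C)(C)C)[C@H]1CC(=O)O[C@@H]1[C@@H]2O[C@@]2(C)[C@H](O[Si](CC)(CC)CC)C/C=C(\C)C(S(=O)(=O)c3ccccc3)S(=O)(=O)c4ccccc4 | intermediate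
35 | (1S,2S,3S,4R,5R,7E,11E,14R)-14-[(tert-butyldimethylsilyl)oxy]-3,4-epoxy-9,9-bis(phenylsulfonyl)-5-[(triethylsilyl)oxy]-17-norcembra-7,11-dien-16,2-olide | C1/C=C(\C)C[C@@H](O[Si](C)(C)C(C)(C)C)[C@H]2CC(=O)O[C@@H]2[C@@H]3O[C@@]3(C)[C@H](O[Si](CC)(CC)CC)C/C=C(\C)C1(S(=O)(=O)c4ccccc4)S(=O)(=O)c5ccccc5 | intermediate
36 | (1S,2S,3S,4R,5R,7E,11E,14R)-14-[(tert-butyldimethylsilyl)oxy]-3,4-epoxy-9-(phenylsulfonyl)-5-[(triethylsilyl)oxy]-17-norcembra-7,11-dien-16,2-olide (C9 epimers) | C1/C=C(\C)C[C@@H](O[Si](C)(C)C(C)(C)C)[C@H]2CC(=O)O[C@@H]2[C@@H]3O[C@@]3(C)[C@H](O[Si](CC)(CC)CC)C/C=C(\C)C1S(=O)(=O)c1ccccc1 | intermediate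
37 | (1S,2S,3S,4R,5R,7E,11E,14R)-14-[(tert-butyldimethylsilyl)oxy]-3,4-epoxy-5-[(triethylsilyl)oxy]-17-norcembra-7,11-dien-16,2-olide | C1/C=C(\C)C[C@@H](O[Si](C)(C)C(C)(C)C)[C@H]2CC(=O)O[C@@H]2[C@@H]3O[C@@]3(C)[C@H](O[Si](CC)(CC)CC)C/C=C(\C)C1 | intermediate
38 | (1S,2S,3S,4R,5R,7E,11E,14R)-14-[(tert-butyldimethylsilyl)oxy]-17-(dimethylamino)-3,4-epoxy-5-[(triethylsilyl)oxy]cembra-7,11-dien-16,2-olide (C15 epimers) | C1/C=C(\C)C[C@@H](O[Si](C)(C)C(C)(C)C)[C@H]2C(CN(C)C)C(=O)O[C@@H]2[C@@H]3O[C@@]3(C)[C@H](O[Si](CC)(CC)CC)C/C=C(\C)C1 | intermediate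
39 | trimethylammonium iodide of 38 (C15 epimers) | C1/C=C(\C)C[C@@H](O[Si](C)(C)C(C)(C)C)[C@H]2C(C[N+](C)(C)C)C(=O)O[C@@H]2[C@@H]3O[C@@]3(C)[C@H](O[Si](CC)(CC)CC)C/C=C(\C)C1.[I-] | intermediate
40 | (1S,2S,3S,4R,5R,7E,11E,14R)-14-[(tert-butyldimethylsilyl)oxy]-3,4-epoxy-5-[(triethylsilyl)oxy]cembra-7,11,15(17)-trien-16,2-olide | C1/C=C(\C)C[C@@H](O[Si](C)(C)C(C)(C)C)[C@H]2C(=C)C(=O)O[C@@H]2[C@@H]3O[C@@]3(C)[C@H](O[Si](CC)(CC)CC)C/C=C(\C)C1 | intermediate
41 | (1S,2S,3S,4S,5R,7E,11E,14R)-14-[(tert-butyldimethylsilyl)oxy]-3,4-epoxy-5-hydroxycembra-7,11,15(17)-trien-16,2-olide | C1/C=C(\C)C[C@@H](O[Si](C)(C)C(C)(C)C)[C@H]2C(=C)C(=O)O[C@@H]2[C@@H]3O[C@@]3(C)[C@H](O)C/C=C(\C)C1 | intermediate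
42 | (1S,2S,3S,4S,5R,7E,11E,14R)-5-acetoxy-14-[(tert-butyldimethylsilyl)oxy]-3,4-epoxycembra-7,11,15(17)-trien-16,2-olide | C1/C=C(\C)C[C@@H](O[Si](C)(C)C(C)(C)C)[C@H]2C(=C)C(=O)O[C@@H]2[C@@H]3O[C@@]3(C)[C@H](OC(C)=O)C/C=C(\C)C1 | intermediate
43 | michaolide F, (1R,2S,3S,4S,5R,7E,11E,14R)-5-acetoxy-3,4-epoxy-14-hydroxycembra-7,11,15(17)-trien-16,2-olide | C=C1C(=O)O[C@H]2[C@H]1[C@H](O)C/C(C)=C/CC/C(C)=C/C[C@@H](OC(C)=O)[C@]1(C)O[C@@H]21 | target

## Step count and least certain steps

Total: 30 steps. Longest linear sequence: 24 steps (steps 1–12 and 19–30, from prenol); the allene branch (steps 13–18) has 6 steps.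

**Step 24 (key step).** The most likely failure is intermolecular alkylation to oligomers if the stationary concentration is too high. Next comes attack through the vinylogous C7 position of the allylic carbanion, or slow ionisation of an allylic C9–sulfonyl bond by the catalyst with sulfonyl migration. Fallback: leave palladium out and close the same bond by direct SN2 alkylation. Starting from alcohol 33, Appel bromination (CBr4, PPh3) gives the C10 allylic bromide F1; slow addition of F1 to Cs2CO3 in DMF at high dilution lets the caesium bis-sulfonyl carbanion displace the primary bromide and returns to the route at 35.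

**Step 25.** The allyl unit C7–C8–C9 left after the second C–S cleavage has two similarly substituted ends, so protonation may shift the olefin to C8=C9 or scramble its geometry. Fallback: divide the reduction into two mechanistically different stages. Starting from 35, a limited amount of Na/Hg at −40 °C stops at mono-sulfone 36, which is isolated. The remaining allylic sulfone is then cleaved by Pd(PPh3)4 (zerovalent palladium) with NaBH4 in THF/i-PrOH at 0 °C, where hydride is delivered through an η3-allyl complex to the less hindered C9 terminus. This returns to the route at 37 and makes no compound outside the list.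

**Step 19.** Incomplete Z-to-E equilibration of the allylborane would give the syn C1/C2 isomer, and the C14 silyloxy centre next to the reacting carbon may oppose the face chosen by the boron ligands and erode selectivity. Fallback: use a configurationally stable pinacol boronate with an external chiral acid. Starting from ester 22, i-Bu2AlH gives aldehyde 23, now isolated. VinylMgBr gives the allylic alcohols F2, ClCO2Me/pyridine the methyl carbonates F3, and copper-catalysed SN2′ borylation (CuCl, Xantphos, KOt-Bu, B2pin2) the E-allyl pinacol boronate F4. F4 is added to aldehyde 14 in the presence of the enantiomer of a 3,3′-bis(2,4,6-triisopropylphenyl)-BINOL hydrogen phosphate that favours Si-face attack, returning to the route at 28.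

**Step 10.** The sulfonyl fluoride may react at the γ-carbon of the allylic anion, or sulfonyl transfer may be slow enough for the anion to decompose. Fallback: introduce the second sulfur at a lower oxidation level. Starting from 11, LiN(SiMe3)2 and PhSSPh give the α-phenylthio sulfone F5, and oxidation with H2O2 and catalytic (NH4)6Mo7O24 in EtOH takes the sulfide to the sulfone and returns to the route at 12.

**Step 5.** The allylborane has to override the anti (erythro) preference of the α,β-epoxy aldehyde, so facial selectivity may be poor. Fallback: run the matched reaction and invert. Starting from 5, the enantiomeric (−)-Ipc2B-allyl reagent gives the (1S)-alcohol F6. Mitsunobu reaction (4-nitrobenzoic acid, PPh3, DIAD) gives the inverted (1R)-4-nitrobenzoate F7, and K2CO3 in MeOH returns to the route at 6.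

## Further compounds

F1 | step 24 | (1S,2S,3S,4R,5R,7E,11E,14R)-10-bromo-14-[(tert-butyldimethylsilyl)oxy]-3,4-epoxy-9,9-bis(phenylsulfonyl)-5-[(triethylsilyl)oxy]-9,10-seco-17-norcembra-7,11-dien-16,2-olide | BrC/C=C(\C)C[C@@H](O[Si](C)(C)C(C)(C)C)[C@H]1CC(=O)O[C@@H]1[C@@H]2O[C@@]2(C)[C@H](O[Si](CC)(CC)CC)C/C=C(\C)C(S(=O)(=O)c3ccccc3)S(=O)(=O)c3ccccc3
F0 | step 25 | none | none
F2 | step 19 | (4R,6E)-4-[(tert-butyldimethylsilyl)oxy]-8-[(4-methoxybenzyl)oxy]-6-methylocta-1,6-dien-3-ol (C3 epimers) | COc1ccc(COC/C=C(\C)C[C@@H](O[Si](C)(C)C(C)(C)C)C(O)C=C)cc1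
F3 | step 19 | (4R,6E)-4-[(tert-butyldimethylsilyl)oxy]-8-[(4-methoxybenzyl)oxy]-6-methylocta-1,6-dien-3-yl methyl carbonate (C3 epimers) | COc1ccc(COC/C=C(\C)C[C@@H](O[Si](C)(C)C(C)(C)C)C(OC(=O)OC)C=C)cc1
F4 | step 19 | 2-[(2E,4R,6E)-4-[(tert-butyldimethylsilyl)oxy]-8-[(4-methoxybenzyl)oxy]-6-methylocta-2,6-dien-1-yl]-4,4,5,5-tetramethyl-1,3,2-dioxaborolane | COc1ccc(COC/C=C(\C)C[C@@H](O[Si](C)(C)C(C)(C)C)/C=C/CB2OC(C)(C)C(C)(C)O2)cc1
F5 | step 10 | triethyl{[(1R,3E)-1-[(2R,3S)-3-{[(4-methoxybenzyl)oxy]methyl}-2-methyloxiran-2-yl]-4-methyl-5-(phenylsulfanyl)-5-(phenylsulfonyl)pent-3-en-1-yl]oxy}silane (C9 epimers) | COc1ccc(COC[C@@H]2O[C@@]2(C)[C@H](O[Si](CC)(CC)CC)C/C=C(\C)C(Sc3ccccc3)S(=O)(=O)c3ccccc3)cc1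
F6 | step 5 | (1S)-1-[(2S,3S)-3-{[(4-methoxybenzyl)oxy]methyl}-2-methyloxiran-2-yl]but-3-en-1-ol | COc1ccc(COC[C@@H]2O[C@@]2(C)[C@@H](O)CC=C)cc1
F7 | step 5 | (1R)-1-[(2S,3S)-3-{[(4-methoxybenzyl)oxy]methyl}-2-methyloxiran-2-yl]but-3-en-1-yl 4-nitrobenzoate | COc1ccc(COC[C@@H]2O[C@@]2(C)[C@H](OC(=O)c3ccc(cc3)[N+](=O)[O-])CC=C)cc1
A1 | alternative 1 | (2Z,7E,11E)-5-acetoxy-14-[(tert-butyldimethylsilyl)oxy]-4-hydroxycembra-2,7,11,15(17)-tetraen-16-oic acid (C1, C4, C5, C14 arranged as in 43) | OC(=O)C(=C)[C@H]1/C=C\[C@@](C)(O)[C@H](OC(C)=O)C/C=C(\C)CC/C=C(\C)C[C@H]1O[Si](C)(C)C(C)(C)C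
A2 | alternative 1 | michaolide F 14-O-tert-butyldimethylsilyl ether | C=C1C(=O)O[C@H]2[C@H]1[C@H](O[Si](C)(C)C(C)(C)C)C/C(C)=C/CC/C(C)=C/C[C@@H](OC(C)=O)[C@]1(C)O[C@@H]21
A3 | alternative 2 | 17-membered C14–O–C17 allylic ether with tributylstannyl on C14, triethylsilyl ethers on the C2 and C16 oxygens and a 4-methoxybenzyl ether on the C5 oxygen | CCCC[Sn](CCCC)(CCCC)[C@H]1OC/C(CO[Si](CC)(CC)CC)=C/[C@H](O[Si](CC)(CC)CC)[C@@H]2O[C@@]2(C)[C@H](OCc3ccc(OC)cc3)C/C=C(\C)CC/C=C(\C)C1
A4 | alternative 2 | ring-contracted 14-membered carbocycle with C14 hydroxyl, C1 stereocentre and protected 2-methylene-1,4-diol unit | O[C@H]1[C@@H](C(=C)CO[Si](CC)(CC)CC)[C@H](O[Si](CC)(CC)CC)[C@@H]2O[C@@]2(C)[C@H](OCc3ccc(OC)cc3)C/C=C(\C)CC/C=C(\C)C1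
A5 | alternative 3 | fully oxygenated seco-diyne with methyl-capped alkynes at C11 and C12 | CC#CC[C@@H](O)[C@H]1C(=C)C(=O)O[C@@H]1[C@@H]2O[C@@]2(C)[C@H](OC(C)=O)C/C=C(\C)CCC#CC
A6 | alternative 3 | 12-demethyl-11,12-didehydromichaolide F (14-membered cycloalkyne) | C1#CC[C@@H](O)[C@H]2C(=C)C(=O)O[C@@H]2[C@@H]3O[C@@]3(C)[C@H](OC(C)=O)C/C=C(\C)CC1
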